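**Retrosynthetic overview**

1. Numbering follows the target SMILES: C1 (exo-methylene), C2, C3 (C=O), O4, C5 (lactone CH–O), C6=C7, C8, C9 (acetoxy CH), C10=C11, C12, C13, C14=C15, C16, C17, C18 (ring fusion). Ring A is the 14-membered carbocycle C5–C18 and ring B the lactone. The strategy rests on C5–C18–C17–C16, the only run of four sp3 carbons in ring A, which ends at olefinic C15: it is drawn as a cyclobutanol (C5 carbinol) whose strained C5–C16 bond is traded for C15–C16.
2. Target ⇐ C9 acetate and C1 methylene installed last ⇐ ring B from a C5 ketone (reduction) and the C18 hydroxyethyl arm (oxidative lactonisation).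
3. Ring A enone 25 ⇐ C15–C16: palladium-catalysed ring-opening macrocyclisation of the 1-alkenylcyclobutanol vinyl iodide 24.
4. 24 ⇐ C5–C6: alkenyllithium 21 plus (R)-cyclobutanone 7 (RAMP-hydrazone alkylation of cyclobutanone), then hydrozirconation–iodination at C15.
5. Chain C6–C15 ⇐ pent-3-yn-1-ol and ethyl but-2-ynoate (syn-carbocupration, C10=C11), asymmetric propargylboration (C9), carboalumination–iodination (C6=C7). Ring order: A (step 13), then B (step 16).

Key step: step 13

Assumption: in step 14 the trisubstituted alkenyl group is taken to act as the larger ketone substituent toward the oxazaborolidine, and in step 8 the R phosphoric acid is taken to direct attack to the Re face. Locants are those of line 1; the CIP descriptor at C5 changes along the route while its spatial arrangement stays, so the SMILES strings are authoritative.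

**Route**

Step 1
Reactants: 1 cyclobutanone; 2 (R)-1-amino-2-(methoxymethyl)pyrrolidine (RAMP)
Product: 3 cyclobutanone RAMP hydrazone
Conditions: 4 Å MS, CH2Cl2, rt
Reagents that add atoms: none
Why: Hydrazone formation by condensation of the unhindered strained ketone with the N-amino group gives the chiral substrate for the RAMP-hydrazone alkylation.

Step 2
Reactants: 3 cyclobutanone RAMP hydrazone; 4 tert-butyl(2-iodoethoxy)dimethylsilane
Product: 6 RAMP hydrazone of (R)-2-[2-(tert-butyldimethylsilyloxy)ethyl]cyclobutanone, via lithium azaenolate 5 (not isolated)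
Conditions: LiN(iPr)2, THF, 0 °C; then 4, −100 → −78 °C
Reagents that add atoms: none
Why: RAMP-hydrazone alkylation (Enders alkylation), in which the methoxy-chelated lithium azaenolate is alkylated by the primary iodide on its open face, which for the R auxiliary should set C18 as R because the new arm outranks the ring methylene in the CIP sense.

Step 3
Reactants: 6 RAMP hydrazone of (R)-2-[2-(tert-butyldimethylsilyloxy)ethyl]cyclobutanone
Product: 7 (R)-2-[2-(tert-butyldimethylsilyloxy)ethyl]cyclobutan-1-one
Conditions: O3, CH2Cl2, −78 °C; N2 purge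
Reagents that add atoms: ozone, [O-][O+]=O
Why: Ozonolytic hydrazone cleavage is neutral and cold, so the α-branched cyclobutanone should be released without enolisation (C18 kept) and with the silyl ether untouched.

Step 4
Reactants: 8 pent-3-yn-1-ol
Product: 9 5-bromopent-2-yne
Conditions: CBr4, PPh3, CH2Cl2, 0 °C
Reagents that add atoms: tetrabromomethane, BrC(Br)(Br)Br
Why: Appel reaction of a primary alcohol, to which the internal alkyne is inert.

Step 5
Reactants: 9 5-bromopent-2-yne; 10 ethyl but-2-ynoate
Product: 13 ethyl (E)-3-methyloct-2-en-6-ynoate, via Grignard reagent 11 (not isolated), via alkenylcopper adduct 12 (not isolated)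
Conditions: Mg, THF; CuBr·SMe2, THF, −78 °C; then 10, −78 °C; aq. NH4Cl, −78 °C
Reagents that add atoms: none
Why: Syn-carbocupration (conjugate addition of an organocopper reagent to an ynoate) followed by protonation of the α-cuprio ester at low temperature, before it can equilibrate through the allenoate, should give the E C10=C11 bond with the chain trans to the ester.

Step 6
Reactants: 13 ethyl (E)-3-methyloct-2-en-6-ynoate
Product: 14 (E)-3-methyloct-2-en-6-yn-1-ol
Conditions: i-Bu2AlH, CH2Cl2, −78 °C; aq. potassium sodium tartrate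
Reagents that add atoms: none
Why: 1,2-Hydride reduction of the enoate with i-Bu2AlH gives the allylic alcohol and leaves the trisubstituted alkene and the alkyne alone.

Step 7
Reactants: 14 (E)-3-methyloct-2-en-6-yn-1-ol
Product: 15 (E)-3-methyloct-2-en-6-ynal
Conditions: MnO2, CH2Cl2, rt
Reagents that add atoms: none
Why: Allylic oxidation with MnO2 is selective for the allylic alcohol and should not isomerise the E enal.

Step 8
Reactants: 15 (E)-3-methyloct-2-en-6-ynal; 16 allenylboronic acid pinacol ester
Product: 17 (4R,5E)-6-methylundec-5-ene-1,9-diyn-4-ol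
Conditions: (R)-3,3'-bis(2,4,6-triisopropylphenyl)-1,1'-binaphthyl-2,2'-diyl hydrogen phosphate [(R)-TRIP] (10 mol%), 4 Å MS, toluene, 0 °C
Reagents that add atoms: none
Why: Chiral-phosphoric-acid-catalysed propargylboration through a closed six-membered transition state (SE2′ of the allenylboronate) gives only the homopropargylic alcohol, and the R catalyst is chosen because it should direct attack to the Re face of the enal, which sets C9 as R.

Step 9
Reactants: 17 (4R,5E)-6-methylundec-5-ene-1,9-diyn-4-ol
Product: 19 (1E,4R,5E)-1-iodo-2,6-dimethylundeca-1,5-dien-9-yn-4-ol, via alkenylalane 18 (not isolated)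
Conditions: Me3Al, Cp2ZrCl2 (25 mol%), CH2Cl2, 0 °C → rt; then I2, THF, −30 °C
Reagents that add atoms: trimethylaluminium, C[Al](C)C; iodine, II
Why: Negishi zirconium-catalysed carboalumination adds methyl and aluminium syn across the terminal alkyne with methyl on C7 (the internal alkyne reacts far more slowly), and iodinolysis of the C–Al bond with retention gives the E C6=C7 vinyl iodide.

Step 10
Reactants: 19 (1E,4R,5E)-1-iodo-2,6-dimethylundeca-1,5-dien-9-yn-4-ol
Product: 20 triisopropylsilyl ether of 19
Conditions: TIPSOTf, 2,6-lutidine, CH2Cl2, 0 °C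
Reagents that add atoms: triisopropylsilyl trifluoromethanesulfonate, CC(C)[Si](C(C)C)(C(C)C)OS(=O)(=O)C(F)(F)F
Why: Silyl ether formation with a silyl triflate and a hindered base protects the C9 alcohol in a form that withstands the organolithium, zirconium and palladium steps ahead.

Step 11
Reactants: 20 triisopropylsilyl ether of 19; 7 (R)-2-[2-(tert-butyldimethylsilyloxy)ethyl]cyclobutan-1-one
Product: 22 (1R,2R)-2-[2-(tert-butyldimethylsilyloxy)ethyl]-1-[(1E,4R,5E)-2,6-dimethyl-4-(triisopropylsilyloxy)undeca-1,5-dien-9-yn-1-yl]cyclobutan-1-ol, via alkenyllithium 21 (not isolated)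
Conditions: t-BuLi, Et2O, −78 °C; then 7, −78 °C; H2O
Reagents that add atoms: none
Why: Iodine–lithium exchange with retention of alkene geometry and 1,2-addition of the alkenyllithium to the strained ketone, which should be faster than enolisation (C18 kept) and should occur trans to the C18 arm, the C5 configuration being of no consequence because C5 becomes a ketone in step 13.

Step 12
Reactants: 22 alkynyl cyclobutanol
Product: 24 (1R,2R)-2-[2-(tert-butyldimethylsilyloxy)ethyl]-1-[(1E,4R,5E,9E)-10-iodo-2,6-dimethyl-4-(triisopropylsilyloxy)undeca-1,5,9-trien-1-yl]cyclobutan-1-ol, via alkenylzirconocene 23 (not isolated)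
Conditions: Cp2Zr(H)Cl (excess), THF, 50 °C; then I2, THF, −78 °C; aq. Na2S2O3
Reagents that add atoms: iodine, II
Why: Schwartz hydrozirconation–iodination, in which syn addition of Zr–H, equilibrated by the excess reagent toward zirconium on the methyl-bearing carbon C15, and iodinolysis with retention give the E C14=C15 vinyl iodide, while the tertiary alcohol is masked in the flask as its zirconium alkoxide and the trisubstituted alkenes are too hindered to react.

Step 13
Reactants: 24 cyclobutanol vinyl iodide
Product: 25 ring A enone, (2E,5R,6E,10E,14R)-14-[2-(tert-butyldimethylsilyloxy)ethyl]-3,7,11-trimethyl-5-(triisopropylsilyloxy)cyclotetradeca-2,6,10-trien-1-one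
Conditions: Pd(OAc)2 (10 mol%), P(tBu)3 (20 mol%), Cs2CO3 (3 equiv), toluene, 60 °C; 24 added by syringe pump to 1 mM
Reagents that add atoms: none
Why: Proposed new method: zerovalent palladium, formed in the flask from Pd(OAc)2 and the phosphine, inserts into the C15–I bond, the carbonate exchanges iodide on divalent palladium for the tertiary cyclobutanolate, β-carbon elimination cleaves the strained C5–C16 bond to release the C5 ketone and place palladium on primary C16, and C(sp2)–C(sp3) reductive elimination joins C15 to C16. The closest known reaction type is the intermolecular palladium-catalysed ring-opening coupling of tertiary cyclobutanols with aryl and alkenyl halides to give γ-substituted ketones, and its use as a ring-closing event is the new element. Ring A closes by reductive elimination from a 15-membered palladacycle that is reached irreversibly because the four-membered ring strain is lost, with high dilution to hold back oligomers. No stereocentre is formed: C5 becomes trigonal, C9 and C18 are untouched and the C14=C15 geometry is carried over with retention. The step needs cleavage of C5–C16 and not C5–C18, which the preference for a primary over a secondary alkylpalladium should secure, reductive elimination ahead of β-hydride loss toward C17, which the bulky electron-rich P(tBu)3 should secure, and neither carbopalladation of C6=C7 nor epimerisation at C18, which the trisubstitution of that alkene and the weak heterogeneous base should secure.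

Step 14
Reactants: 25 ring A enone
Product: 26 ring A allylic alcohol (5R,9R,18R; C5 arranged as in the target)
Conditions: (S)-2-methyl-CBS-oxazaborolidine (1 equiv), catecholborane, toluene, −78 °C; MeOH
Reagents that add atoms: none
Why: Corey–Bakshi–Shibata reduction with catecholborane is 1,2-selective for enones, and with the alkenyl group as the large substituent the S oxazaborolidine should deliver hydride to the face that gives the C5 carbinol of target configuration (R descriptor at this stage), which leads to the trans-fused lactone.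

Step 15
Reactants: 26 ring A allylic alcohol
Product: 27 ring A diol with free C3 and C5 hydroxyls
Conditions: HF·pyridine, pyridine, THF, 0 °C
Reagents that add atoms: none
Why: Selective silyl ether cleavage, because buffered HF·pyridine removes the unhindered primary tert-butyldimethylsilyl ether much faster than the hindered secondary triisopropylsilyl ether.

Step 16
Reactants: 27 ring A diol
Product: 28 trans-fused γ-lactone (rings A and B, C9 silyl ether, C2 still CH2)
Conditions: TEMPO (cat.), PhI(OAc)2, CH2Cl2, rt
Reagents that add atoms: none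
Why: TEMPO/PhI(OAc)2 oxidative lactonisation of the 1,4-diol, in which the primary alcohol is oxidised first, the aldehyde is trapped by the C5 hydroxyl as a five-membered lactol and this is oxidised to the lactone faster than the hindered secondary allylic alcohol, so ring B closes with C5 and C18 unchanged.

Step 17
Reactants: 28 trans-fused γ-lactone
Product: 30 2-(dimethylaminomethyl) lactone (C2 epimers), via lithium enolate 29 (not isolated)
Conditions: LiN(iPr)2, THF, −78 °C; then CH2=NMe2+ I−, −78 → 0 °C
Reagents that add atoms: dimethylmethyleneammonium iodide, C=[N+](C)C.[I-]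
Why: Mannich reaction of the lactone lithium enolate with the iminium salt (first stage of the Eschenmoser methylenation) introduces C1 at C2, whose configuration is irrelevant.

Step 18
Reactants: 30 2-(dimethylaminomethyl) lactone
Product: 32 α-methylene lactone with C9 triisopropylsilyl ether, via ammonium iodide 31 (not isolated)
Conditions: MeI, CH2Cl2, rt; then aq. NaHCO3, rt
Reagents that add atoms: none
Why: Quaternisation of the amine and base-induced E1cB loss of trimethylamine (second stage of the Eschenmoser methylenation) give the exocyclic C1=C2 double bond.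

Step 19
Reactants: 32 α-methylene lactone with C9 triisopropylsilyl ether
Product: 33 C9 alcohol (desacetyl target)
Conditions: Bu4NF, AcOH, THF, 0 °C → rt
Reagents that add atoms: none
Why: Fluoride-mediated silyl ether deprotection, buffered with acetic acid so that basic fluoride does not attack the Michael-acceptor lactone.

Step 20
Reactants: 33 C9 alcohol
Product: 34 CNP0206931.1
Conditions: Ac2O, pyridine, DMAP (cat.), CH2Cl2, 0 °C
Reagents that add atoms: acetic anhydride, CC(=O)OC(C)=O
Why: DMAP-catalysed esterification of the secondary allylic alcohol gives the C9 acetate with retention of configuration.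

**Compound list**

1 | cyclobutanone | O=C1CCC1 | starting material
2 | (R)-1-amino-2-(methoxymethyl)pyrrolidine (RAMP) | COC[C@H]1CCCN1N | starting material
3 | (R)-N-cyclobutylidene-2-(methoxymethyl)pyrrolidin-1-amine | COC[C@H]1CCCN1N=C1CCC1 | intermediate
4 | tert-butyl(2-iodoethoxy)dimethylsilane | CC(C)(C)[Si](C)(C)OCCI | starting material
5 | lithium azaenolate of 3 | COC[C@H]1CCCN1N([Li])C1=CCC1 | intermediate
6 | (R)-N-[(2R)-2-[2-(tert-butyldimethylsilyloxy)ethyl]cyclobutylidene]-2-(methoxymethyl)pyrrolidin-1-amine | COC[C@H]1CCCN1N=C1CC[C@@H]1CCO[Si](C)(C)C(C)(C)C | intermediate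
7 | (R)-2-[2-(tert-butyldimethylsilyloxy)ethyl]cyclobutan-1-one | O=C1CC[C@@H]1CCO[Si](C)(C)C(C)(C)C | intermediate
8 | pent-3-yn-1-ol | CC#CCCO | starting material
9 | 5-bromopent-2-yne | CC#CCCBr | intermediate
10 | ethyl but-2-ynoate | CC#CC(=O)OCC | starting material
11 | pent-3-ynylmagnesium bromide | CC#CCC[Mg]Br | intermediate
12 | ethyl (Z)-2-cuprio-3-methyloct-2-en-6-ynoate | CCOC(=O)/C([Cu])=C(\C)CCC#CC | intermediate
13 | ethyl (E)-3-methyloct-2-en-6-ynoate | CCOC(=O)/C=C(\C)CCC#CC | intermediate
14 | (E)-3-methyloct-2-en-6-yn-1-ol | OC/C=C(\C)CCC#CC | intermediate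
15 | (E)-3-methyloct-2-en-6-ynal | O=C/C=C(\C)CCC#CC | intermediate
16 | allenylboronic acid pinacol ester | C=C=CB1OC(C)(C)C(C)(C)O1 | starting material
17 | (4R,5E)-6-methylundec-5-ene-1,9-diyn-4-ol | C#CC[C@@H](O)/C=C(\C)CCC#CC | intermediate
18 | (E)-alkenyl(dimethyl)alane of 17 as its dimethylaluminium alkoxide | C[Al](C)/C=C(\C)C[C@@H](O[Al](C)C)/C=C(\C)CCC#CC | intermediate
19 | (1E,4R,5E)-1-iodo-2,6-dimethylundeca-1,5-dien-9-yn-4-ol | I/C=C(\C)C[C@@H](O)/C=C(\C)CCC#CC | intermediate
20 | [(1E,4R,5E)-1-iodo-2,6-dimethylundeca-1,5-dien-9-yn-4-yl]oxy-triisopropylsilane | I/C=C(\C)C[C@@H](O[Si](C(C)C)(C(C)C)C(C)C)/C=C(\C)CCC#CC | intermediate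
21 | (E)-alkenyllithium from 20 (Li on C6) | [Li]/C=C(\C)C[C@@H](O[Si](C(C)C)(C(C)C)C(C)C)/C=C(\C)CCC#CC | intermediate
22 | (1R,2R)-2-[2-(tert-butyldimethylsilyloxy)ethyl]-1-[(1E,4R,5E)-2,6-dimethyl-4-(triisopropylsilyloxy)undeca-1,5-dien-9-yn-1-yl]cyclobutan-1-ol | CC(C)(C)[Si](C)(C)OCC[C@H]1CC[C@]1(O)/C=C(\C)C[C@@H](O[Si](C(C)C)(C(C)C)C(C)C)/C=C(\C)CCC#CC | intermediate
23 | C15 alkenylzirconocene chloride of 22 as its zirconocene chloride alkoxide (cyclopentadienyl drawn σ-bonded) | CC(C)(C)[Si](C)(C)OCC[C@H]1CC[C@]1(O[Zr](Cl)(C1C=CC=C1)C1C=CC=C1)/C=C(\C)C[C@@H](O[Si](C(C)C)(C(C)C)C(C)C)/C=C(\C)CC/C=C(\C)[Zr](Cl)(C1C=CC=C1)C1C=CC=C1 | intermediate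
24 | (1R,2R)-2-[2-(tert-butyldimethylsilyloxy)ethyl]-1-[(1E,4R,5E,9E)-10-iodo-2,6-dimethyl-4-(triisopropylsilyloxy)undeca-1,5,9-trien-1-yl]cyclobutan-1-ol | CC(C)(C)[Si](C)(C)OCC[C@H]1CC[C@]1(O)/C=C(\C)C[C@@H](O[Si](C(C)C)(C(C)C)C(C)C)/C=C(\C)CC/C=C(\C)I | intermediate
25 | (2E,5R,6E,10E,14R)-14-[2-(tert-butyldimethylsilyloxy)ethyl]-3,7,11-trimethyl-5-(triisopropylsilyloxy)cyclotetradeca-2,6,10-trien-1-one (ring A enone, C5 ketone) | CC(C)(C)[Si](C)(C)OCC[C@@H]1C(=O)/C=C(\C)C[C@@H](O[Si](C(C)C)(C(C)C)C(C)C)/C=C(\C)CC/C=C(\C)CC1 | intermediate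
26 | (1R,2E,5R,6E,10E,14R)-14-[2-(tert-butyldimethylsilyloxy)ethyl]-3,7,11-trimethyl-5-(triisopropylsilyloxy)cyclotetradeca-2,6,10-trien-1-ol | CC(C)(C)[Si](C)(C)OCC[C@@H]1[C@@H](O)/C=C(\C)C[C@@H](O[Si](C(C)C)(C(C)C)C(C)C)/C=C(\C)CC/C=C(\C)CC1 | intermediate
27 | (1R,2E,5R,6E,10E,14R)-14-(2-hydroxyethyl)-3,7,11-trimethyl-5-(triisopropylsilyloxy)cyclotetradeca-2,6,10-trien-1-ol | OCC[C@@H]1[C@@H](O)/C=C(\C)C[C@@H](O[Si](C(C)C)(C(C)C)C(C)C)/C=C(\C)CC/C=C(\C)CC1 | intermediate
28 | trans-fused γ-lactone of rings A and B: C3 carbonyl, C2 methylene group CH2, C9 triisopropylsilyl ether, (6E,10E,14E), (5R,9R,18R) | O=C1O[C@H]2/C=C(\C)C[C@@H](O[Si](C(C)C)(C(C)C)C(C)C)/C=C(\C)CC/C=C(\C)CC[C@@H]2C1 | intermediate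
29 | lithium enolate of 28 (C2=C3–OLi) | C1=C(O[Li])O[C@H]2/C=C(\C)C[C@@H](O[Si](C(C)C)(C(C)C)C(C)C)/C=C(\C)CC/C=C(\C)CC[C@H]12 | intermediate
30 | 28 carrying CH2NMe2 on C2 (Mannich base, C2 epimers) | CN(C)CC1C(=O)O[C@H]2/C=C(\C)C[C@@H](O[Si](C(C)C)(C(C)C)C(C)C)/C=C(\C)CC/C=C(\C)CC[C@H]12 | intermediate
31 | trimethylammonium iodide of 30 | C[N+](C)(C)CC1C(=O)O[C@H]2/C=C(\C)C[C@@H](O[Si](C(C)C)(C(C)C)C(C)C)/C=C(\C)CC/C=C(\C)CC[C@H]12.[I-] | intermediate
32 | α-methylene lactone with C9 triisopropylsilyl ether (5S,9R,18R) | C=C1C(=O)O[C@H]2/C=C(\C)C[C@@H](O[Si](C(C)C)(C(C)C)C(C)C)/C=C(\C)CC/C=C(\C)CC[C@H]12 | intermediate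
33 | α-methylene lactone with free C9 hydroxyl (5S,9R,18R) | C=C1C(=O)O[C@H]2/C=C(\C)C[C@@H](O)/C=C(\C)CC/C=C(\C)CC[C@H]12 | intermediate
34 | CNP0206931.1, C9 acetate (5S,9R,18R; 6E,10E,14E) | C=C1C(=O)O[C@H]2/C=C(\C)C[C@@H](OC(C)=O)/C=C(\C)CC/C=C(\C)CC[C@H]12 | target

**Step count and risks**

Total: 20 steps. Longest linear sequence: 17 steps (8 → 34, steps 4–20); the cyclobutanone branch (steps 1–3) joins at step 11.

Step 13 (most likely to fail). The ring closure may lose to intermolecular coupling, to cleavage of the C5–C18 bond, to β-hydride loss from the C16 alkylpalladium or to base-induced isomerisation of the new enone. The fallback closes the same C15–C16 bond by a B-alkyl Suzuki–Miyaura macrocyclisation, which is known chemistry. It sets out from vinyl iodide 20. Iodine–lithium exchange (t-BuLi, Et2O, −78 °C) and trapping with paraformaldehyde should give the allylic alcohol F1. Hydrozirconation–iodination of its alkyne (Cp2Zr(H)Cl, THF, 50 °C; I2) should give the C15 vinyl iodide F2, and MnO2 the C5 enal F3. A syn-selective asymmetric allylboration of F3 with (Z)-5-(tert-butyldimethylsilyloxy)pent-2-enylboronic acid pinacol ester under (R)-TRIP catalysis should set C5 and C18 together in the homoallylic alcohol F4, which carries a vinyl group (C17=C16) on C18. Hydroboration of that vinyl group with 9-BBN and intramolecular coupling with the C15 iodide (Pd(dppf)Cl2, AsPh3, Cs2CO3, DMF/THF/H2O, high dilution) should close ring A and return to the route at alcohol 26.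

Step 12. Regiocontrol of the Zr–H addition may be incomplete on an alkyne flanked only by methyl and methylene, and the alkenylcyclobutanol or the silyl ethers may erode under hot excess hydride and iodine. The fallback installs the halide before the fragments are joined, as a bromide that survives a selective iodine–magnesium exchange. It sets out from allylic alcohol 14. Hydrozirconation (excess Cp2Zr(H)Cl, THF, 50 °C) and N-bromosuccinimide should give the bromodienol F5, which can be freed from its regioisomer at this inexpensive stage. MnO2 should give the enal F6, propargylboration as in step 8 the alcohol F7, carboalumination–iodination as in step 9 the iodo bromide F8, and TIPSOTf the silyl ether F9. iPrMgCl·LiCl should exchange only the alkenyl iodide, and the alkenylmagnesium reagent with LaCl3·2LiCl should add to ketone 7 to give the bromo cyclobutanol F10. Under the conditions of step 13 the vinyl bromide takes the place of the iodide, and the route is rejoined at enone 25.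

Step 14. Facial selectivity may be poor if the macrocycle conformation overrides the catalyst or if the branched C18 side, not the alkenyl side, behaves as the large group. The fallback relies on substrate control and inversion. It sets out from enone 25. Luche reduction (NaBH4, CeCl3·7H2O, MeOH, −78 °C) should give the C5 alcohols; the epimer of target configuration is 26 itself. The C5 epimer F11 is inverted by a Mitsunobu reaction with 4-nitrobenzoic acid (PPh3, DIAD, toluene) to the ester F12, and methanolysis (K2CO3, MeOH) returns to the route at 26.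

**Further compounds**

F1 | step 13 | (2E,5R,6E)-3,7-dimethyl-5-(triisopropylsilyloxy)dodeca-2,6-dien-10-yn-1-ol | OC/C=C(\C)C[C@@H](O[Si](C(C)C)(C(C)C)C(C)C)/C=C(\C)CCC#CC
F2 | step 13 | (2E,5R,6E,10E)-11-iodo-3,7-dimethyl-5-(triisopropylsilyloxy)dodeca-2,6,10-trien-1-ol | OC/C=C(\C)C[C@@H](O[Si](C(C)C)(C(C)C)C(C)C)/C=C(\C)CC/C=C(\C)I
F3 | step 13 | (2E,5R,6E,10E)-11-iodo-3,7-dimethyl-5-(triisopropylsilyloxy)dodeca-2,6,10-trienal | O=C/C=C(\C)C[C@@H](O[Si](C(C)C)(C(C)C)C(C)C)/C=C(\C)CC/C=C(\C)I
F4 | step 13 | syn homoallylic alcohol: C5 carbinol, C18 bearing vinyl and 2-(tert-butyldimethylsilyloxy)ethyl, C15 vinyl iodide, C5 and C18 arranged as in 26 | CC(C)(C)[Si](C)(C)OCC[C@@H](C=C)[C@@H](O)/C=C(\C)C[C@@H](O[Si](C(C)C)(C(C)C)C(C)C)/C=C(\C)CC/C=C(\C)I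
F5 | step 12 | (2E,6E)-7-bromo-3-methylocta-2,6-dien-1-ol | OC/C=C(\C)CC/C=C(\C)Br
F6 | step 12 | (2E,6E)-7-bromo-3-methylocta-2,6-dienal | O=C/C=C(\C)CC/C=C(\C)Br
F7 | step 12 | (4R,5E,9E)-10-bromo-6-methylundeca-5,9-dien-1-yn-4-ol | C#CC[C@@H](O)/C=C(\C)CC/C=C(\C)Br
F8 | step 12 | (1E,4R,5E,9E)-10-bromo-1-iodo-2,6-dimethylundeca-1,5,9-trien-4-ol | I/C=C(\C)C[C@@H](O)/C=C(\C)CC/C=C(\C)Br
F9 | step 12 | triisopropylsilyl ether of F8 | I/C=C(\C)C[C@@H](O[Si](C(C)C)(C(C)C)C(C)C)/C=C(\C)CC/C=C(\C)Br
F10 | step 12 | C15 bromo analogue of 24 | CC(C)(C)[Si](C)(C)OCC[C@H]1CC[C@]1(O)/C=C(\C)C[C@@H](O[Si](C(C)C)(C(C)C)C(C)C)/C=C(\C)CC/C=C(\C)Br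
F11 | step 14 | C5 epimer of 26 | CC(C)(C)[Si](C)(C)OCC[C@@H]1[C@H](O)/C=C(\C)C[C@@H](O[Si](C(C)C)(C(C)C)C(C)C)/C=C(\C)CC/C=C(\C)CC1
F12 | step 14 | 4-nitrobenzoate of 26 | CC(C)(C)[Si](C)(C)OCC[C@@H]1[C@@H](OC(=O)c2ccc(cc2)[N+](=O)[O-])/C=C(\C)C[C@@H](O[Si](C(C)C)(C(C)C)C(C)C)/C=C(\C)CC/C=C(\C)CC1
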